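## The problem

CNP0315707.1, compound 24 below, is a trans-fused hydroazulene of the daucane type in which a cyclopentane (C1–C5) and a cycloheptane (C1, C5–C10) share the C1–C5 bond; daucane numbering is used throughout, with α the face of H5 and β the face of the C1 methyl group. It carries six stereocentres (C1, C4, C5, C6, C8, C9), an 8α,9α-epoxide and a 1,3-diol whose tertiary oxygen O4, not the secondary O6, bears the vanilloyl group. C1 is an all-carbon quaternary centre with no heteroatom next to it, so it has to be set by an enantioselective or relayed C–C bond formation and then serves as the reference for the rest. C5 is epimerisable as long as C4 is a ketone; once it is trans to the C1 methyl group, the α face of C4 is open to an isopropyl nucleophile, and the α hydroxyl on C6 can later deliver the epoxide oxygen to the α face of C8=C9. The groups that do not survive rough treatment are the trisubstituted epoxide (acid, strong nucleophiles), the tertiary aryl ester next to a free secondary alcohol (base-induced O4→O6 acyl shift, ionisation at C4 in acid) and the free phenol, so all three should appear late. The ester must moreover be made on a hindered tertiary alcohol in the presence of a secondary one. The feature that opens the skeleton is that the seven-membered ring with its C8 methyl group, together with the chain C2–C3–C4, is a p-tolyl ring with a three-carbon tether into which one carbon, C5, has been inserted between the ipso carbon C1 and an ortho carbon C6, so that a carbene at C5, next to the C4 carbonyl, can form C5–C1 and C5–C6 and close both rings in one step.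

## Retrosynthesis

**Phenol and epoxide: 24 ⇒ 23 ⇒ 22.** The phenol O–H and the two epoxide C–O bonds are made last. The phenol of 24 is carried as the benzyl ether 23 and freed by hydrogenolysis once no alkene is left. The epoxide of 23 is cut at C8–O and C9–O back to the homoallylic alcohol 22. Cutting here keeps the epoxide out of every basic or acidic step and lets the free α hydroxyl on C6 direct the oxygen to the α face. The forward reaction must leave the tertiary ester where it is.

**Ester: 22 ⇒ 21 ⇒ 18 + 19.** The acyl C–O4 bond is cut next. O6 has to be masked while O4 is acylated, because a free secondary alcohol would react first; the triisopropylsilyl ether 21 is chosen because this silyl group is slow to migrate between oxygens. The pieces are the sesquiterpene alcohol 18 and commercial 4-(benzyloxy)-3-methoxybenzoic acid 19, activated as chloride 20. The forward step is the acylation of a hindered tertiary alkoxide.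

**Isopropyl group: 18 ⇒ 17 ⇒ 16.** Cutting the C4–isopropyl bond gives the silyl-protected ketone 17, made from hydroxy ketone 16. This cut is preferred to forming the C4–O bond on a C4–H compound, which would need a late C–H oxidation. It asks for a non-basic organometallic addition from the α face, which the trans ring fusion should provide.

**C6 oxygen: 16 ⇒ 15 ⇒ 14.** The C6–O bond is traced, by way of boronate 15, to a conjugate addition at the β-carbon of enone 14, with C5 protonated in the same operation. The neighbouring cut, hydration of a C6=C7 bond within a C6=C7–C8=C9 diene, is rejected: four diene carbons compete for the boron of any hydroborating agent, and the trisubstituted end is both the more electron-rich and the less hindered. In 14 the only electrophilic alkene carbon is C6 and the C8=C9 bond is isolated. The forward reaction must choose the α face of C6 and leave C5 trans.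

**C5=C6 bond and C1 methyl: 14 ⇒ 13 ⇒ 12 ⇒ 11.** The enone double bond comes from dehydrogenation of the regiodefined silyl enol ether 13. Enol ether 13 is the trapped form of enolate 12, which arises by reductive cleavage of cyclopropyl ketone 11; the C5–CH2 bond is broken and the CH2 becomes the C1 methyl group. Because C1 is quaternary, the dehydrogenation can only go toward C6.

**Cyclopropane: 11 ⇒ 10 ⇒ 9 ⇒ 8.** The two cyclopropane bonds (C1–CH2, C5–CH2) of 11, and of its carbinol 10, are cut back to allylic alcohol 9, whose carbinol centre comes from a catalyst-controlled reduction of enone 8. Direct copper-catalysed asymmetric conjugate methylation of 8 would be shorter, but a ring-fused, tetrasubstituted enone lies outside the substrate range for which that reaction is established. The relay (reduction, directed cyclopropanation, oxidation, ring opening) uses only standard reactions and sets C1 with the selectivity of the ketone reduction.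

**C6=C7 saturation: 8 ⇒ 7.** Enone 8 is the 7,8-dihydro derivative of trienone 7. The C6=C7 bond is removed because, if it were kept, the later enolate chemistry at C5 would run through a cross-conjugated trienolate that can be protonated at C5, C7 or C9 with no control element. The forward step must reduce the cis-disubstituted bond and leave the trisubstituted and tetrasubstituted ones.

**Both rings: 7 ⇒ 6 ⇒ 5 ⇒ 4, key step.** Cutting C5–C1 and C5–C6 of 7, through its unconjugated isomer 6 and norcaradiene 5, opens both rings and returns the p-tolyl diazoketone 4. No other single cut removes two rings and two skeletal bonds and ends in an achiral benzene derivative. The tolyl methyl group becomes the C8 methyl, the diazoketone carbonyl becomes C4, and the C8=C9 bond is left in place.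

**Diazoketone: 4 ⇒ 3 + 2.** The C4–C5 bond is made by acylating (trimethylsilyl)diazomethane 2 with the chloride 3 of commercial acid 1.

## Roads not taken

**Alternative 1:** The C4–O bond is cut and formed last by Hofmann–Löffler–Freytag chemistry. The N-bromo-N-(2,2,2-trifluoroethyl) carbamate A2, carried on O6 of the C4–H compound, is photolysed; the nitrogen radical abstracts H4, C4 takes up bromine, and Ag2CO3-promoted closure with hydrolysis gives the 4,6-cyclic carbonate A1.
- Merits: no organometallic addition to a hindered ketone is needed, and in A1 the two oxygens sit in a ring that cannot suffer silyl or acyl migration. In these respects it is better than the chosen plan, which has to protect O6 and acylate a tertiary alkoxide.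
- Weak points: the whole skeleton, the C4 isopropyl centre, C5, C6 and the epoxide must already be in place in A2, so the alternative does not answer how the rings are built. A radical bromination and a silver-assisted ionisation are run beside an epoxide. Once C4 is brominated, loss of HBr competes with closure, and the configuration at C4 depends on which face the tethered oxygen reaches. A1 must still be opened so that the aroyl group ends on the tertiary oxygen.
- Comparison: the chosen plan sets C4 by a carbonyl addition steered by the ring fusion and keeps the epoxide out of all radical and Lewis acid steps.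

**Alternative 2:** C7–C8 and C1–C10 are cut. The 2-siloxydiene A3 and methyl 2-diazobut-3-enoate A4 react under Rh2(S-DOSP)4 by cyclopropanation and divinylcyclopropane Cope rearrangement to give the bicyclic keto ester A5.
- Merits: the step is convergent and catalytic, it sets the C1 quaternary centre enantioselectively in the ring-forming event, and it delivers the C4 ketone, the C6 oxygen (as enol ether) and the C8=C9 bond at once. This is better than the chosen plan, which needs a four-step relay for C1 and a separate oxygenation at C6.
- Weak points: in A5, C8 carries an ester where the target has a methyl group, so a multistep reduction of a conjugated ester is added. The carbenoid must select the enol ether double bond of the hindered cross-conjugated diene A3. C5 and C6 still have to be set from A5, a masked 1,3-diketone in which C5 epimerises freely.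
- Comparison: the chosen plan takes the C8 methyl group and the C8=C9 bond directly from the tolyl ring and closes both rings of the skeleton from a precursor that is one step from a commercial acid.

**Alternative 3:** The C6–O and C9–O bonds are cut. Tetraphenylporphyrin-sensitised singlet oxygen adds across C6 and C9 of the 6,8-diene A6 to give the endoperoxide A7.
- Merits: oxygen enters C6 regioselectively without first removing and then re-installing unsaturation, so the reduction of step 3 and the dehydrogenation of step 8 would not be needed. Both oxygens arrive on one face in a single event. The route to the oxygenated ring is shorter than in the chosen plan.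
- Weak points: in A7 the second oxygen sits on C9 with a C7=C8 double bond, which is not the target pattern (8,9-epoxide, C7 methylene), so the peroxide must be reduced and the allylic system reworked. Diene A6 requires C5 to be set by a protonation for which the structure offers no control.
- Comparison: the chosen plan pays two redox steps but arrives at exactly the C6 alcohol with an untouched C8=C9 bond, so that one hydroxyl-directed epoxidation finishes the ring.

Key step: step 2

Remark on locants: systematic names use azulene numbering, in which azulene C1, C3a, C8a, C8, C6 and C5 are daucane C4, C1, C5, C6, C8 and C9; the Why lines use daucane numbering.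

Assumption: in step 9 the (R,R) antipode of the bisphosphine is taken to be the one that sends boron to the Si (α) face of C6; if the sense is the reverse, the (S,S) antipode is used with no other change.

## Steps

Step 1
Reactants: 1 3-(4-methylphenyl)propanoic acid; 2 (trimethylsilyl)diazomethane
Product: 4 1-diazo-4-(4-methylphenyl)butan-2-one, via 3-(4-methylphenyl)propanoyl chloride 3 (not isolated)
Conditions: (COCl)2, cat. DMF, CH2Cl2, 0 °C → rt, then evaporate; 2 (2 equiv), THF–MeCN, 0 °C → rt
Reagents that add atoms: oxalyl chloride, O=C(Cl)C(=O)Cl (chlorine of 3)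
Why: Oxalyl chloride/DMF converts the acid into chloride 3, which acylates the nucleophilic carbon of 2 with loss of Me3SiCl (Arndt–Eistert-type diazoketone synthesis); the silyl reagent avoids diazomethane.

Step 2
Reactants: 4 1-diazo-4-(4-methylphenyl)butan-2-one
Product: 7 6-methyl-3,4-dihydroazulen-1(2H)-one, via norcaradiene 5 (not isolated), via 6-methyl-3,8a-dihydroazulen-1(2H)-one 6 (not isolated)
Conditions: Rh2(OAc)4 (1 mol %), CH2Cl2, reflux, slow addition of 4; then Et3N, rt
Reagents that add atoms: none
Why: Rh2(OAc)4 decomposes diazoketone 4 to a rhodium carbene at C5, which cyclopropanates the ipso–ortho π bond of the tolyl ring (C1–C6); the closest known reaction type is the intramolecular Buchner reaction of 1-diazo-4-arylbutan-2-ones to dihydroazulenones. The five-membered ring closes in this cyclopropanation, because the three-atom tether C2–C3–C4 lets the carbene reach only the ipso carbon and its neighbour (C5–C1 and C5–C6 formed, norcaradiene 5). The seven-membered ring then arises by thermal disrotatory 6π electrocyclic opening of the C1–C6 bond of 5, so it consists of the six arene carbons plus C5 (trienone 6). Et3N moves the C5 proton and brings the triene into conjugation with the ketone, giving 7 with C5=C1 as the only enone bond. No stereocentre survives, since the sp3 centre at C5 of 6 is erased by this isomerisation. The step needs chemoselectivity for arene addition over carbene dimerisation and benzylic C–H insertion, which slow addition at high dilution and the tether length should secure. Regiochemistry is not at issue, because the para methyl group makes the two ipso–ortho bonds equivalent and ends on C8.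

Step 3
Reactants: 7 6-methyl-3,4-dihydroazulen-1(2H)-one
Product: 8 6-methyl-3,4,7,8-tetrahydroazulen-1(2H)-one
Conditions: KO2CN=NCO2K, AcOH, MeOH, 0 °C → rt
Reagents that add atoms: none
Why: Diimide, released from the azodicarboxylate by acid, transfers two hydrogens in a concerted syn fashion and reacts fastest with the least substituted double bond, so the cis-disubstituted C6=C7 bond should be reduced ahead of the trisubstituted C8=C9 and the tetrasubstituted enone bond. No metal is present that could isomerise the remaining alkenes.

Step 4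
Reactants: 8 6-methyl-3,4,7,8-tetrahydroazulen-1(2H)-one
Product: 9 (1S)-6-methyl-1,2,3,4,7,8-hexahydroazulen-1-ol
Conditions: (R)-2-methyl-CBS-oxazaborolidine (20 mol %), catecholborane, toluene, −78 °C
Reagents that add atoms: none
Why: Corey–Bakshi–Shibata reduction: the tetrasubstituted alkene acts as the large substituent and the C3 methylene as the small one, so hydride is delivered to one face and gives the (S) carbinol at C4. Catecholborane is used so that the C8=C9 bond is not hydroborated; this centre is a relay and is removed in step 6.

Step 5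
Reactants: 9 (1S)-6-methyl-1,2,3,4,7,8-hexahydroazulen-1-ol
Product: 10 (1R,7R,8S)-4-methyltricyclo[5.3.1.0(1,7)]undec-3-en-8-ol
Conditions: Et2Zn, CH2I2, CH2Cl2, −10 → 0 °C
Reagents that add atoms: diiodomethane, ICI
Why: Hydroxyl-directed Simmons–Smith cyclopropanation (Furukawa conditions): the zinc alkoxide of 9 holds the iodomethylzinc carbenoid on the hydroxyl face of the adjacent tetrasubstituted alkene, so the CH2 group (the future C1 methyl carbon) is added syn to O4 and fixes C1 and C5. The remote, undirected C8=C9 bond reacts far more slowly.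

Step 6
Reactants: 10 (1R,7R,8S)-4-methyltricyclo[5.3.1.0(1,7)]undec-3-en-8-ol
Product: 11 (1R,7R)-4-methyltricyclo[5.3.1.0(1,7)]undec-3-en-8-one
Conditions: Dess–Martin periodinane, pyridine, CH2Cl2, 0 °C → rt
Reagents that add atoms: none
Why: Dess–Martin oxidation of a secondary alcohol under buffered conditions that do not ionise the cyclopropylcarbinyl system; the stereochemical information now rests in the cyclopropane.

Step 7
Reactants: 11 (1R,7R)-4-methyltricyclo[5.3.1.0(1,7)]undec-3-en-8-one
Product: 13 trimethyl{[(3aR)-3a,6-dimethyl-2,3,3a,4,7,8-hexahydroazulen-1-yl]oxy}silane, via lithium enolate 12 (not isolated)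
Conditions: Li, NH3(l)–THF, t-BuOH (1 equiv), −78 °C; isoprene; evaporate NH3; Me3SiCl, Et3N, THF, −78 → 0 °C
Reagents that add atoms: chlorotrimethylsilane, C[Si](C)(C)Cl; lithium, [Li] (counter-ion of 12)
Why: Dissolving-metal reductive cleavage of a conjugated cyclopropyl ketone: the ketyl opens the cyclopropane bond that overlaps with the carbonyl π system, here the exocyclic C5–CH2 bond and not the C1–C5 bond lying in the plane of the five-membered ring. This leaves CH3 on C1 with (R) configuration and the regiodefined C4–C5 enolate 12, whose regiochemistry is stored by silylation on oxygen.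

Step 8
Reactants: 13 trimethyl{[(3aR)-3a,6-dimethyl-2,3,3a,4,7,8-hexahydroazulen-1-yl]oxy}silane
Product: 14 (3aR)-3a,6-dimethyl-3,3a,4,7-tetrahydroazulen-1(2H)-one
Conditions: Pd(OAc)2 (10 mol %), O2 (1 atm), DMSO, rt
Reagents that add atoms: none
Why: Saegusa–Ito dehydrogenation: the palladium enolate formed at C5 can undergo β-hydride elimination only toward C6, because C1 is quaternary, which gives the C5=C6 enone and leaves the isolated C8=C9 bond in place.

Step 9
Reactants: 14 (3aR)-3a,6-dimethyl-3,3a,4,7-tetrahydroazulen-1(2H)-one
Product: 16 (3aR,8S,8aS)-8-hydroxy-3a,6-dimethyl-3,3a,4,7,8,8a-hexahydroazulen-1(2H)-one, via boronate 15 (not isolated)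
Conditions: CuCl (5 mol %), (R,R)-2,3-bis(tert-butylmethylphosphino)quinoxaline (5 mol %), NaOtBu (10 mol %), B2pin2, MeOH, THF, rt; then NaBO3·4H2O, THF–H2O, rt
Reagents that add atoms: bis(pinacolato)diboron, CC1(C)OB(OC1(C)C)B1OC(C)(C)C(C)(C)O1 (boron of 15); sodium perborate, [Na+].[O-]OB=O (oxygen on C6)
Why: Copper-boryl conjugate addition (catalytic asymmetric β-borylation of an enone) puts boron on C6, the face (Si, α) being chosen by the chiral bisphosphine so that it does not depend on the remote C1 centre, and perborate replaces boron by hydroxyl with retention. C5 is protonated and, being epimerisable, should settle under the mildly basic oxidation as the trans-fused epimer, in which C2, C4 and O6 are all equatorial on the seven-membered ring and only the C1 methyl is axial.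

Step 10
Reactants: 16 (3aR,8S,8aS)-8-hydroxy-3a,6-dimethyl-3,3a,4,7,8,8a-hexahydroazulen-1(2H)-one
Product: 17 (3aR,8S,8aS)-3a,6-dimethyl-8-[(triisopropylsilyl)oxy]-3,3a,4,7,8,8a-hexahydroazulen-1(2H)-one
Conditions: i-Pr3SiOTf, 2,6-lutidine, CH2Cl2, −78 → 0 °C
Reagents that add atoms: triisopropylsilyl trifluoromethanesulfonate, CC(C)[Si](C(C)C)(C(C)C)OS(=O)(=O)C(F)(F)F
Why: Silylation of the secondary alcohol with a silyl triflate and a hindered base is mild enough for a β-hydroxy ketone; the triisopropylsilyl group is chosen because it resists 1,5 oxygen-to-oxygen migration in step 12.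

Step 11
Reactants: 17 (3aR,8S,8aS)-3a,6-dimethyl-8-[(triisopropylsilyl)oxy]-3,3a,4,7,8,8a-hexahydroazulen-1(2H)-one
Product: 18 (1R,3aR,8S,8aS)-3a,6-dimethyl-1-(propan-2-yl)-8-[(triisopropylsilyl)oxy]-1,2,3,3a,4,7,8,8a-octahydroazulen-1-ol
Conditions: i-PrMgCl, CeCl3 (anhydrous), THF, −78 °C
Reagents that add atoms: isopropylmagnesium chloride, CC(C)[Mg]Cl
Why: Organocerium 1,2-addition, used because the weakly basic reagent suppresses enolisation at C5, β-elimination of the silyloxy group and reduction by β-hydride transfer. In the trans-fused ketone the β face of C4 is screened by the C1 methyl group, which stands 1,3 to the carbonyl carbon, whereas the equatorial silyloxy group on C6 lies near the plane of the rings; isopropyl should therefore enter from the α face (syn to H5) and give the (4R) tertiary alcohol with O4 β.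

Step 12
Reactants: 18 (1R,3aR,8S,8aS)-3a,6-dimethyl-1-(propan-2-yl)-8-[(triisopropylsilyl)oxy]-1,2,3,3a,4,7,8,8a-octahydroazulen-1-ol; 19 4-(benzyloxy)-3-methoxybenzoic acid
Product: 21 (1R,3aR,8S,8aS)-3a,6-dimethyl-1-(propan-2-yl)-8-[(triisopropylsilyl)oxy]-1,2,3,3a,4,7,8,8a-octahydroazulen-1-yl 4-(benzyloxy)-3-methoxybenzoate, via 4-(benzyloxy)-3-methoxybenzoyl chloride 20 (not isolated)
Conditions: 19, (COCl)2, cat. DMF, CH2Cl2, rt, then evaporate; 18, LiN(SiMe3)2, THF, −78 °C; add 20, −78 → 0 °C
Reagents that add atoms: oxalyl chloride, O=C(Cl)C(=O)Cl (chlorine of 20)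
Why: Acylation of a lithium tertiary alkoxide with an aroyl chloride is the standard way to esterify a hindered tertiary alcohol. Deprotonation at −78 °C and the bulky silyl ether on O6 are meant to prevent silyl transfer to O4, and the phenol is masked as a benzyl ether.

Step 13
Reactants: 21 (1R,3aR,8S,8aS)-3a,6-dimethyl-1-(propan-2-yl)-8-[(triisopropylsilyl)oxy]-1,2,3,3a,4,7,8,8a-octahydroazulen-1-yl 4-(benzyloxy)-3-methoxybenzoate
Product: 22 (1R,3aR,8S,8aS)-8-hydroxy-3a,6-dimethyl-1-(propan-2-yl)-1,2,3,3a,4,7,8,8a-octahydroazulen-1-yl 4-(benzyloxy)-3-methoxybenzoate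
Conditions: HF·pyridine, pyridine, THF, 0 °C → rt
Reagents that add atoms: none
Why: Fluoride-mediated desilylation under weakly acidic, buffered conditions frees O6 without generating an alkoxide, which would invite O4→O6 acyl migration; benzyl ether, ester and alkene are inert.

Step 14
Reactants: 22 (1R,3aR,8S,8aS)-8-hydroxy-3a,6-dimethyl-1-(propan-2-yl)-1,2,3,3a,4,7,8,8a-octahydroazulen-1-yl 4-(benzyloxy)-3-methoxybenzoate
Product: 23 (1R,4R,5S,6S,8R,9S)-8,9-epoxy-6-hydroxydaucan-4-yl 4-(benzyloxy)-3-methoxybenzoate
Conditions: VO(acac)2 (5 mol %), t-BuOOH, CH2Cl2, 0 °C → rt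
Reagents that add atoms: tert-butyl hydroperoxide, CC(C)(C)OO
Why: Hydroxyl-directed epoxidation of a homoallylic alcohol: the vanadium alkoxide formed at O6 carries the tert-butyl peroxide ligand and transfers oxygen to the face of the C8=C9 bond on which O6 sits (α), setting C8 (R) and C9 (S). The phenol is protected and is not exposed to the oxidant.

Step 15
Reactants: 23 (1R,4R,5S,6S,8R,9S)-8,9-epoxy-6-hydroxydaucan-4-yl 4-(benzyloxy)-3-methoxybenzoate
Product: 24 (1R,4R,5S,6S,8R,9S)-8,9-epoxy-6-hydroxydaucan-4-yl 4-hydroxy-3-methoxybenzoate (CNP0315707.1)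
Conditions: H2 (1 atm), Pd/C (10%), EtOAc, rt
Reagents that add atoms: none
Why: Hydrogenolysis of the aryl benzyl ether over Pd/C under neutral conditions; no alkene remains, and the trialkyl-substituted epoxide and the tertiary aryl ester are not benzylic and should persist.

## Compound list

1 | 3-(4-methylphenyl)propanoic acid | Cc1ccc(CCC(=O)O)cc1 | starting material
2 | (trimethylsilyl)diazomethane | C[Si](C)(C)C=[N+]=[N-] | starting material
3 | 3-(4-methylphenyl)propanoyl chloride | Cc1ccc(CCC(=O)Cl)cc1 | intermediate
4 | 1-diazo-4-(4-methylphenyl)butan-2-one | Cc1ccc(CCC(=O)C=[N+]=[N-])cc1 | intermediate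
5 | 8-methyltricyclo[4.4.0.0(1,5)]deca-7,9-dien-4-one (norcaradiene; racemic, one enantiomer drawn) | O=C1CC[C@]23[C@H]1[C@H]2C=C(C)C=C3 | intermediate
6 | 6-methyl-3,8a-dihydroazulen-1(2H)-one (racemic) | O=C1CCC2=CC=C(C)C=CC12 | intermediate
7 | 6-methyl-3,4-dihydroazulen-1(2H)-one | O=C1CCC2=C1C=CC(C)=CC2 | intermediate
8 | 6-methyl-3,4,7,8-tetrahydroazulen-1(2H)-one | O=C1CCC2=C1CCC(C)=CC2 | intermediate
9 | (1S)-6-methyl-1,2,3,4,7,8-hexahydroazulen-1-ol | O[C@H]1CCC2=C1CCC(C)=CC2 | intermediate
10 | (1R,7R,8S)-4-methyltricyclo[5.3.1.0(1,7)]undec-3-en-8-ol (CH2 bridge across daucane C1–C5, syn to the hydroxyl) | O[C@H]1CC[C@@]23C[C@@]12CCC(C)=CC3 | intermediate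
11 | (1R,7R)-4-methyltricyclo[5.3.1.0(1,7)]undec-3-en-8-one | O=C1CC[C@@]23C[C@@]12CCC(C)=CC3 | intermediate
12 | lithium (3aR)-3a,6-dimethyl-2,3,3a,4,7,8-hexahydroazulen-1-olate | [Li+].[O-]C1=C2CCC(C)=CC[C@@]2(C)CC1 | intermediate
13 | trimethyl{[(3aR)-3a,6-dimethyl-2,3,3a,4,7,8-hexahydroazulen-1-yl]oxy}silane | C[Si](C)(C)OC1=C2CCC(C)=CC[C@@]2(C)CC1 | intermediate
14 | (3aR)-3a,6-dimethyl-3,3a,4,7-tetrahydroazulen-1(2H)-one | O=C1CC[C@]2(C)CC=C(C)CC=C12 | intermediate
15 | (3aR,8S,8aR)-3a,6-dimethyl-8-(4,4,5,5-tetramethyl-1,3,2-dioxaborolan-2-yl)-3,3a,4,7,8,8a-hexahydroazulen-1(2H)-one | O=C1CC[C@]2(C)CC=C(C)C[C@H](B3OC(C)(C)C(C)(C)O3)[C@H]21 | intermediate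
16 | (3aR,8S,8aS)-8-hydroxy-3a,6-dimethyl-3,3a,4,7,8,8a-hexahydroazulen-1(2H)-one | O=C1CC[C@]2(C)CC=C(C)C[C@H](O)[C@H]21 | intermediate
17 | (3aR,8S,8aS)-3a,6-dimethyl-8-[(triisopropylsilyl)oxy]-3,3a,4,7,8,8a-hexahydroazulen-1(2H)-one | O=C1CC[C@]2(C)CC=C(C)C[C@H](O[Si](C(C)C)(C(C)C)C(C)C)[C@H]21 | intermediate
18 | (1R,3aR,8S,8aS)-3a,6-dimethyl-1-(propan-2-yl)-8-[(triisopropylsilyl)oxy]-1,2,3,3a,4,7,8,8a-octahydroazulen-1-ol | O[C@@]1(C(C)C)CC[C@]2(C)CC=C(C)C[C@H](O[Si](C(C)C)(C(C)C)C(C)C)[C@H]21 | intermediate
19 | 4-(benzyloxy)-3-methoxybenzoic acid | COc1cc(C(=O)O)ccc1OCc1ccccc1 | starting material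
20 | 4-(benzyloxy)-3-methoxybenzoyl chloride | COc1cc(C(=O)Cl)ccc1OCc1ccccc1 | intermediate
21 | (1R,3aR,8S,8aS)-3a,6-dimethyl-1-(propan-2-yl)-8-[(triisopropylsilyl)oxy]-1,2,3,3a,4,7,8,8a-octahydroazulen-1-yl 4-(benzyloxy)-3-methoxybenzoate | COc1cc(C(=O)O[C@@]2(C(C)C)CC[C@]3(C)CC=C(C)C[C@H](O[Si](C(C)C)(C(C)C)C(C)C)[C@H]32)ccc1OCc1ccccc1 | intermediate
22 | (1R,3aR,8S,8aS)-8-hydroxy-3a,6-dimethyl-1-(propan-2-yl)-1,2,3,3a,4,7,8,8a-octahydroazulen-1-yl 4-(benzyloxy)-3-methoxybenzoate | COc1cc(C(=O)O[C@@]2(C(C)C)CC[C@]3(C)CC=C(C)C[C@H](O)[C@H]32)ccc1OCc1ccccc1 | intermediate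
23 | (1R,4R,5S,6S,8R,9S)-8,9-epoxy-6-hydroxydaucan-4-yl 4-(benzyloxy)-3-methoxybenzoate (8α,9α-epoxide, 6α-OH, 5α-H, 4β-O-acyl) | COc1cc(C(=O)O[C@@]2(C(C)C)CC[C@]3(C)C[C@@H]4O[C@]4(C)C[C@H](O)[C@H]32)ccc1OCc1ccccc1 | intermediate
24 | (1R,4R,5S,6S,8R,9S)-8,9-epoxy-6-hydroxydaucan-4-yl 4-hydroxy-3-methoxybenzoate (CNP0315707.1) | COc1cc(C(=O)O[C@@]2(C(C)C)CC[C@]3(C)C[C@@H]4O[C@]4(C)C[C@H](O)[C@H]32)ccc1O | target

## Step count and least certain steps

Total: 15 steps. Longest linear sequence: 15 steps (1 → 24); acid 19 enters in step 12.

**Step 2 (key step).** The most likely failures are carbene dimerisation or azine formation if the stationary concentration of 4 is too high, and rearrangement of the norcaradiene/cycloheptatriene pair into the aromatic 2-tetralone skeleton by formal aromatic substitution, which acid or a Lewis-acidic metal promotes. The fallback sets out from acid 1, lets the carbene meet an ordinary alkene instead of the arene, and comes back at 7 by way of norcaradiene 5. Birch reduction of 1 (Li, NH3, t-BuOH, THF, −78 °C) would give 3-(4-methylcyclohexa-1,4-dien-1-yl)propanoic acid F1. Conversion into the acid chloride and acylation of 2 as in step 1 would give 1-diazo-4-(4-methylcyclohexa-1,4-dien-1-yl)butan-2-one F2. Rh2(OAc)4-catalysed intramolecular cyclopropanation of the trisubstituted ring alkene, the standard route to bicyclo[3.1.0]hexan-2-ones, forms the same C5–C1 and C5–C6 bonds and would give 8-methyltricyclo[4.4.0.0(1,5)]dec-8-en-4-one F3; no aromatic substitution path exists at this stage. Addition of bromine to the remaining C8=C9 bond (Br2, CH2Cl2, −78 °C) would give 8,9-dibromo-8-methyltricyclo[4.4.0.0(1,5)]decan-4-one F4. Twofold dehydrobromination with DBU (toluene, 80 °C), the classical way to cycloheptatrienes from Birch-derived norcarenes, would give norcaradiene 5, which opens to 6 and is conjugated by the same base to 7 without meeting acid.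

**Step 3.** Chemoselectivity may be lost, with diimide also saturating the trisubstituted C8=C9 bond or stalling before C6=C7 is consumed, because all three double bonds of 7 are conjugated. The fallback sets out from 7, postpones the saturation and comes back at 11. CBS reduction of 7 as in step 4 would give (1S)-6-methyl-1,2,3,4-tetrahydroazulen-1-ol F5. Directed cyclopropanation as in step 5 would give (1R,7S,8S)-4-methyltricyclo[5.3.1.0(1,7)]undeca-3,5-dien-8-ol F6. Dess–Martin oxidation would give (1R,7S)-4-methyltricyclo[5.3.1.0(1,7)]undeca-3,5-dien-8-one F7. In this dienone the cis-disubstituted C6=C7 bond belongs to an ordinary diene, and hydrogenation with RhCl(PPh3)3/H2, which discriminates di- from trisubstituted alkenes on steric grounds, leads to 11.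

**Step 9.** Three things may go wrong: poor facial selectivity of the boryl addition at C6, since the substrate offers little bias of its own; protonation or equilibration at C5 toward the cis ring fusion; and base-induced drift of the skipped dienone into full conjugation through the acidic C7 hydrogens. The fallback sets out from 14, replaces the conjugate addition by hydroxyl-directed chemistry and comes back at 16. Reduction of 14 with (S)-2-methyl-CBS-oxazaborolidine/catecholborane would give (1R,3aR)-3a,6-dimethyl-1,2,3,3a,4,7-hexahydroazulen-1-ol F8, with the hydroxyl α. VO(acac)2/t-BuOOH epoxidation, directed to the hydroxyl face and selective for the allylic alcohol, would give the 5α,6α-epoxy-4α-alcohol F9. Dess–Martin oxidation would give the 5α,6α-epoxy ketone F10. SmI2 (THF–MeOH, −78 °C) cleaves the C5–O bond next to the carbonyl and, after equilibration at C5, leads to 16 with the C6 configuration fixed by the directed epoxidation.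

**Step 12.** The hindered tertiary alkoxide may acylate slowly, and 1,5 oxygen-to-oxygen silyl migration would expose the far more reactive secondary alkoxide and place the ester on O6. The fallback sets out from 16, uses a protecting group that cannot migrate and comes back at 22. 4-Methoxybenzyl 2,2,2-trichloroacetimidate with cat. Sc(OTf)3 would give (3aR,8S,8aS)-8-[(4-methoxybenzyl)oxy]-3a,6-dimethyl-3,3a,4,7,8,8a-hexahydroazulen-1(2H)-one F11. i-PrMgCl/CeCl3 as in step 11 would give (1R,3aR,8S,8aS)-8-[(4-methoxybenzyl)oxy]-3a,6-dimethyl-1-(propan-2-yl)-1,2,3,3a,4,7,8,8a-octahydroazulen-1-ol F12. Acylation with 20 as in step 12 would give (1R,3aR,8S,8aS)-8-[(4-methoxybenzyl)oxy]-3a,6-dimethyl-1-(propan-2-yl)-1,2,3,3a,4,7,8,8a-octahydroazulen-1-yl 4-(benzyloxy)-3-methoxybenzoate F13. DDQ in CH2Cl2–pH 7 buffer removes the 4-methoxybenzyl group and leads to 22.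

## Further compounds

F1 | step 2 | 3-(4-methylcyclohexa-1,4-dien-1-yl)propanoic acid | CC1=CCC(CCC(=O)O)=CC1
F2 | step 2 | 1-diazo-4-(4-methylcyclohexa-1,4-dien-1-yl)butan-2-one | CC1=CCC(CCC(=O)C=[N+]=[N-])=CC1
F3 | step 2 | 8-methyltricyclo[4.4.0.0(1,5)]dec-8-en-4-one (racemic, one enantiomer drawn) | O=C1CC[C@]23[C@H]1[C@H]2CC(C)=CC3
F4 | step 2 | 8,9-dibromo-8-methyltricyclo[4.4.0.0(1,5)]decan-4-one (trans-dibromide; racemic, one diastereomer drawn) | O=C1CC[C@]23[C@H]1[C@H]2C[C@](C)(Br)[C@@H](Br)C3
F5 | step 3 | (1S)-6-methyl-1,2,3,4-tetrahydroazulen-1-ol | O[C@H]1CCC2=C1C=CC(C)=CC2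
F6 | step 3 | (1R,7S,8S)-4-methyltricyclo[5.3.1.0(1,7)]undeca-3,5-dien-8-ol | O[C@H]1CC[C@@]23C[C@@]12C=CC(C)=CC3
F7 | step 3 | (1R,7S)-4-methyltricyclo[5.3.1.0(1,7)]undeca-3,5-dien-8-one | O=C1CC[C@@]23C[C@@]12C=CC(C)=CC3
F8 | step 9 | (1R,3aR)-3a,6-dimethyl-1,2,3,3a,4,7-hexahydroazulen-1-ol | O[C@@H]1CC[C@]2(C)CC=C(C)CC=C12
F9 | step 9 | 5α,6α-epoxy-4α-alcohol: the 8,8a-epoxide (azulene locants) of F8 on the hydroxyl face, daucane descriptors (1R,4R,5S,6S) | O[C@@H]1CC[C@]2(C)CC=C(C)C[C@@H]3O[C@]123
F10 | step 9 | 5α,6α-epoxy ketone: the 8,8a-epoxide (azulene locants) of 14 with oxygen α, daucane descriptors (1R,5R,6S) | O=C1CC[C@]2(C)CC=C(C)C[C@@H]3O[C@]123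
F11 | step 12 | (3aR,8S,8aS)-8-[(4-methoxybenzyl)oxy]-3a,6-dimethyl-3,3a,4,7,8,8a-hexahydroazulen-1(2H)-one | O=C1CC[C@]2(C)CC=C(C)C[C@H](OCc3ccc(OC)cc3)[C@H]21
F12 | step 12 | (1R,3aR,8S,8aS)-8-[(4-methoxybenzyl)oxy]-3a,6-dimethyl-1-(propan-2-yl)-1,2,3,3a,4,7,8,8a-octahydroazulen-1-ol | O[C@@]1(C(C)C)CC[C@]2(C)CC=C(C)C[C@H](OCc3ccc(OC)cc3)[C@H]21
F13 | step 12 | (1R,3aR,8S,8aS)-8-[(4-methoxybenzyl)oxy]-3a,6-dimethyl-1-(propan-2-yl)-1,2,3,3a,4,7,8,8a-octahydroazulen-1-yl 4-(benzyloxy)-3-methoxybenzoate | COc1cc(C(=O)O[C@@]2(C(C)C)CC[C@]3(C)CC=C(C)C[C@H](OCc4ccc(OC)cc4)[C@H]32)ccc1OCc1ccccc1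
A1 | alternative 1 | 4,6-cyclic carbonate of 8α,9α-epoxy-5αH-daucane-4β,6α-diol | O=C1O[C@@]2(C(C)C)CC[C@]3(C)C[C@@H]4O[C@]4(C)C[C@H](O1)[C@H]32
A2 | alternative 1 | 8α,9α-epoxy-4βH,5αH-daucan-6α-yl N-bromo-N-(2,2,2-trifluoroethyl)carbamate | CC(C)[C@@H]1CC[C@]2(C)C[C@@H]3O[C@]3(C)C[C@H](OC(=O)N(Br)CC(F)(F)F)[C@H]21
A3 | alternative 2 | 2-{1-[(tert-butyldimethylsilyl)oxy]ethenyl}-3-methylcyclopent-2-en-1-one | C=C(O[Si](C)(C)C(C)(C)C)C1=C(C)CCC1=O
A4 | alternative 2 | methyl 2-diazobut-3-enoate | C=CC(=[N+]=[N-])C(=O)OC
A5 | alternative 2 | methyl (8aR)-4-[(tert-butyldimethylsilyl)oxy]-8a-methyl-3-oxo-1,2,3,5,8,8a-hexahydroazulene-6-carboxylate | O=C1CC[C@]2(C)CC=C(C(=O)OC)CC(O[Si](C)(C)C(C)(C)C)=C21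
A6 | alternative 3 | 5αH-dauca-6,8-dien-4β-ol | O[C@@]1(C(C)C)CC[C@]2(C)CC=C(C)C=C[C@H]21
A7 | alternative 3 | 6α,9α-epidioxy-5αH-dauc-7-en-4β-ol | O[C@@]1(C(C)C)CC[C@]2(C)C[C@@H]3OO[C@@H](C=C3C)[C@H]21
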